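(The data stem from a simulated flask on assumed constants, noise included.)

- ash: G 30 mM; J 11 mM (held); run made earlier
- flask: G 20 mM; J 11 mM (held); time 5.0 d
ash run (percent of the G charged)

| time / h | E / % | G / % |
|---|---|---|
| 1.00 | 5.4 | 92.7 |
| 3.00 | 14.0 | 77.0 |
| 6.00 | 27.5 | 53.6 |
| 8.00 | 36.6 | 39.6 |
| 12.0 | 44.3 | 15.4 |

(readings scatter by 1 percentage point)
- the best time, 5.0 d at the latest, for E
- the amount of E, in percent of the G charged, at that time
- the earlier runs were read with a standard deviation of 1 percentage point
- at the start none of J is in solution
- a reading of G is of its free form alone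

**One step.** I began from a one-step world, in which G falls by a fixed fraction each hour, so the flask would trace the ash run in percent and reach the 15.4% of G read there after 12.0 h.

**Fixed rate.** The second way held the loss of G in mM per hour fixed instead, and it put that same percent in the flask after 8.00 h.

**Which cheats.** The ash readings chose between them. From the first stretch (1.00 h to 3.00 h) to the last (8.00 h to 12.0 h) the fractional rate climbed from 0.0928 h⁻¹ to 0.236 h⁻¹, a factor of 2.54, while the rate in mM moved from 2.36 mM h⁻¹ to 1.82 mM h⁻¹, a factor of 0.771. So I dropped the fixed fraction and read the ash run as apparent zero order in G.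

**Charge time.** I took the rate between 3.00 h and 8.00 h, 2.24 mM h⁻¹, and called the charge of G divided by it the charge time, 8.91 h or 0.371 d for this flask. In the ash readings the share of lost G appearing as E had dropped from 0.604 to 0.318, so I placed the peak of E in this flask near that time. For its height I had the highest ash reading, 44.3%.

**The forecast.** It gave 0.35 d and 47%, holding that “the same mM rate should hold”; its time stands below mine and its amount above.

**The flask.** E peaked at 48.9% after 0.415 d, which is 1.12 charge times.

    G + Q ⇌ E (K = 1400 L mol⁻¹, k = 260 L mol⁻¹ h⁻¹)
    G + Q ⇌ X (K = 8700 L mol⁻¹, k = 110 L mol⁻¹ h⁻¹)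
    J ⇌ Q, rate k3*(csat - [Q]) (kL = 0.230 h⁻¹)

**Small charge.** In this flask E stood at 46.4% after 0.332 d and at 46.6% after 0.519 d, a span that holds the charge time. The flask with 5.0 mM of G had, at the same rate read from the ash run, a charge time of 2.23 h, so its 5.0 d spanned 53.8 of them against 13.5 here, and it ended with G at 0.89% and E at 13.8%.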